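The readings were generated by integration from invented constants, noise included.

The time asked, 12 h, lies 6.00 h beyond the last reading of the north-east flask, which is the flask in question, so its target must be carried forward past the readings.

all flasks: substrate 0.80 M; gas phase 45 mM (held)
- north-east: the very flask that is asked about, followed so far
- flask: time 12 h

north-east run (percent of the substrate charged)

| time / h | target / % |
|---|---|
| 0.500 | 6.9 |
| 0.667 | 9.5 |
| 1.00 | 13.9 |
| 1.50 | 20.3 |
| 2.50 | 29.0 |
| 4.00 | 36.2 |
| 6.00 | 38.0 |

(each reading ± 0.5 percentage points)

- percentages count the substrate that a species holds: one side product B counts as two
- at the start none of the gas is dissolved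
- steps thought possible: gas phase <-> dissolved gas; dissolved gas <-> dormant form; substrate -> side product A; substrate + dissolved gas -> target; dissolved gas + target -> over-reaction product; substrate + target -> side product B

- amount of target at 12 h, in percent of the substrate charged
- concentration of dissolved gas in solution at 12 h, in percent of saturation

My reckoning begins with the first hour of the north-east readings, which gives a making constant of 0.139 h⁻¹. If substrate decays at that constant, 43.4 % of it stands at 6.00 h, feeding target at 0.0604 h⁻¹. The last two readings still rise by 0.00900 h⁻¹, so the loss is the difference. Divided by the 38.0 % of target, it gives 0.135 h⁻¹, and so 5.13 h, the half-life of target against its losses with nothing fed in. This is a pseudo-first-order figure, which assumes that the loss per unit of target stays as it was at 6.00 h.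

Counting 1.17 half-lives takes the reading down to 16.9 %. The objection is that remaining substrate still feeds target. Holding the feed at its rate at 6.00 h, and damping what it adds by the same loss, raises the figure to 33.0 %, but the substrate behind that feed falls meanwhile, so the figure is generous. I commit to the middle, 24.9 %. If uptake follows the gap below saturation, the whole gap is set against the making constant, and the entire loss of target at 12 h is counted as demand for gas, about 75.8 % of saturation remains. That figure is soft, for the possible step to the dormant form is not counted in it.

The forecast gives 27 % and 72 %, expecting “the target to have fallen to the high twenties or lower, and the solution to be well recovered but not fully saturated”. Its target stands 2.1 percentage points above mine, and its gas is lower than mine.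

The flask gives 22.8 % and 86.2 %.

    gas phase ⇌ dissolved gas, rate k1*(csat - [dissolved gas]) (kL = 0.0910 min⁻¹)
    dissolved gas ⇌ dormant form (K = 15.0, k = 0.00180 min⁻¹)
    substrate → side product A (k = 4.40 × 10⁻⁴ min⁻¹)
    substrate + dissolved gas → target (k = 0.170 L mol⁻¹ min⁻¹)
    dissolved gas + target → over-reaction product (k = 0.0610 L mol⁻¹ min⁻¹)
    substrate + target → side product B (k = 0.00380 L mol⁻¹ min⁻¹)

At 3.87 h this flask used dissolved gas for target 2.6 times as fast as for over-reaction product. At 12.0 h, with 1.01 % substrate left, that ratio was 0.12, and over-reaction product held 39.8 %. The bare count fell 5.9 points short of this flask, which held 14.7 % substrate at 6.00 h. For the neighbour left until 20 h, 1.56 half-lives take the 22.8 % of target to 7.73 %; that neighbour holds 7.19 % of target.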